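**Plan**

- Retrosynthetic cuts: (a) the benzylic C‑3(furan)–O‑7(flavan) bond of a temporary pyran ring, together with eight benzyl ethers and a C‑8 bromine (one hydrogenolysis); (b) the furan C‑3–C‑3a bond (acetal Friedel–Crafts); (c) the methine–C‑2 bond and the O‑7–C‑3 bond together (oxa‑Diels–Alder).
- Enabling feature: the diarylmethine carbon sits on flavan C‑6 between the C‑5 and C‑7 phenol oxygens, so its benzhydrol is a latent o‑quinone methide (O‑7=C‑7–C‑6=C‑methine). C‑2/C‑3 of the dihydrobenzofuran (O‑bearing at C‑2, benzylic at C‑3) is a latent (Z)‑1‑aryloxy‑2‑alkoxyethene.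
- Forward, flavan half: (+)‑epicatechin → perbenzylation → C‑8 bromination → C‑6 formylation → ortho‑debenzylation → aryl Grignard addition (benzhydrol 9). Other half: 3,5‑bis(benzyloxy)phenol → enol ether 13.
- Ring order: temporary pyran (step 9) → furan ring (step 10) → pyran re‑opened and all protecting groups removed (step 11).
- Stereochemistry: flavan (2S,3S) from the chiral pool. Methine (R) and furan C‑2 (S) come from the endo transition state of the (E)‑o‑quinone methide with the (Z)‑enol ether (relative) under chiral phosphoric acid control (absolute). The furan C‑3 centre is transient.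

Key step: step 9

Assumptions: (+)‑epicatechin (2S,3S) is taken as commercially available; the ortho‑debenzylation of step 5 is written at O‑7, and if O‑5 is freed instead the temporary pyran forms on the other side of C‑6 and steps 6–11 converge on the same target.

**Route**

Step 1
Reactants: 1 (+)-epicatechin
Product: 2 5,7,3',4'-tetra-O-benzyl-(+)-epicatechin
Conditions: BnBr (4.4 equiv), K2CO3, DMF, 0 °C → rt, Ar
Reagents that add atoms: benzyl bromide BrCc1ccccc1
Why: Williamson etherification of the four phenols in the presence of the non‑ionised secondary alcohol; no stereocentre is touched.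

Step 2
Reactants: 2 5,7,3',4'-tetra-O-benzyl-(+)-epicatechin
Product: 3 3,5,7,3',4'-penta-O-benzyl-(+)-epicatechin
Conditions: NaH, BnBr, cat. Bu4NI, DMF, 0 °C → rt
Reagents that add atoms: benzyl bromide BrCc1ccccc1
Why: Williamson etherification of the C‑3 alkoxide, so that every hydroxyl carries the same hydrogenolysable group and none can add to the later o‑quinone methide.

Step 3
Reactants: 3 penta-O-benzyl-(+)-epicatechin
Product: 4 8-bromo-penta-O-benzyl-(+)-epicatechin
Conditions: NBS (1.0 equiv), CH2Cl2, −78 °C → rt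
Reagents that add atoms: N-bromosuccinimide O=C1CCC(=O)N1Br
Why: electrophilic aromatic bromination of benzylated flavan‑3‑ols goes to C‑8, the less hindered A‑ring position, and the bromine then blocks C‑8 until the last step.

Step 4
Reactants: 4 8-bromo-penta-O-benzyl-(+)-epicatechin
Product: 6 8-bromo-penta-O-benzyl-(+)-epicatechin-6-carbaldehyde, via C-6 iminium chloride 5 (not isolated)
Conditions: POCl3, DMF, 0 → 60 °C; then ice/H2O
Reagents that add atoms: N,N-dimethylformamide CN(C)C=O; water O
Why: Vilsmeier–Haack formylation at C‑6, the only free position of the phloroglucinol‑type A ring (ortho to both benzyloxy groups, para to O‑1), the catechol ether rings being far less nucleophilic.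

Step 5
Reactants: 6 8-bromo-penta-O-benzyl-(+)-epicatechin-6-carbaldehyde
Product: 7 8-bromo-3,5,3',4'-tetra-O-benzyl-7-hydroxy-(+)-epicatechin-6-carbaldehyde
Conditions: MgBr2·OEt2 (3 equiv), toluene–Et2O, rt → 60 °C; then 1 M HCl
Reagents that add atoms: none
Why: chelation‑controlled ether cleavage, in which Mg bridges the formyl oxygen and an ortho ether oxygen so that bromide removes only a benzyl group next to the carbonyl, and the resulting phenoxide–aldehyde chelate protects the second ortho ether.

Step 6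
Reactants: 7 7-hydroxy aldehyde; 8 4-bromo-1,2-bis(benzyloxy)benzene
Product: 9 6-{[3,4-bis(benzyloxy)phenyl](hydroxy)methyl}-8-bromo-3,5,3',4'-tetra-O-benzyl-(+)-epicatechin (7-OH free; both carbinol epimers)
Conditions: 8, Mg, THF (ArMgBr, 2.5 equiv); add 7, THF, −78 → 0 °C; sat. NH4Cl; filtration through Et3N‑treated silica
Reagents that add atoms: none
Why: Grignard addition to the aldehyde after the first equivalent has deprotonated the phenol; the carbinol configuration is irrelevant because it is erased in step 9.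

Step 7
Reactants: 10 3,5-bis(benzyloxy)phenol; 11 2-bromo-1,1-diethoxyethane
Product: 12 1,3-bis(benzyloxy)-5-(2,2-diethoxyethoxy)benzene
Conditions: K2CO3, cat. KI, DMF, 110 °C
Reagents that add atoms: none
Why: Williamson O‑alkylation of the phenoxide with the primary bromide.

Step 8
Reactants: 12 aryloxyacetaldehyde diethyl acetal
Product: 13 (Z)-1,3-bis(benzyloxy)-5-[(2-ethoxyethenyl)oxy]benzene
Conditions: iPr2NEt (1.5 equiv), then TMSOTf (1.2 equiv), CH2Cl2, −40 → 0 °C; aq. NaHCO3; chromatography on Et3N‑treated silica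
Reagents that add atoms: none
Why: acetal‑to‑enol‑ether elimination, in which the silyl triflate ionises the acetal and the amine deprotonates the oxocarbenium ion at the α‑carbon; the (Z)‑1,2‑dioxygenated alkene is expected to predominate and is separated from any (E) isomer.

Step 9
Reactants: 9 o-hydroxybenzhydrol; 13 (Z)-enol ether
Product: 15 all-cis ethoxy acetal cycloadduct (temporary pyran ring O-7–CH(OEt)–CH(OAr)–CH(Ar)–C-6), via o-quinone methide 14 (not isolated)
Conditions: TRIP (10 mol %, whichever enantiomer leads to 15), 13 (1.5 equiv), 5 Å MS, toluene, 0 °C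
Reagents that add atoms: none
Why: The phosphoric acid dehydrates 9 to the (E)‑o‑quinone methide 14 (O‑7=C‑7–C‑6=C‑methine) and stays hydrogen‑bonded to its carbonyl oxygen, and 14 reacts as a 1‑oxadiene with 13 in an asynchronous inverse‑electron‑demand oxa‑Diels–Alder reaction in which the methine–C‑2 bond leads and the O‑7–C‑3 bond follows. The closest known reaction type is the chiral‑phosphoric‑acid‑catalysed [4+2] cycloaddition of o‑quinone methides, generated in situ from o‑hydroxybenzhydrols, with enecarbamates, vinyl sulfides and enol ethers to give 2‑hetero‑substituted 4‑arylchromans. The pyran ring is closed by [4+2] cycloaddition (C–C bond first, then C–O bond at the oxocarbenium‑like carbon). The methine carbon and C‑2 become cis on the new ring because the aryl group is "outside" on the (E)‑methide and both oxygen substituents of the (Z)‑alkene are endo, which is the (R)/(S) pair of the target; the absolute sense comes from the catalyst, the flavan stereocentres being too remote to interfere, and screening shows which enantiomer of the acid has the required facial preference. The step needs regioselectivity, secured by the ethoxy group being the stronger donor so that the methine bonds to the aryloxy‑bearing carbon, and chemoselectivity, secured by the single free phenol (one o‑quinone methide only), the bromine at C‑8 and the higher nucleophilicity of the enol ether compared with the benzylated arene rings.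

Step 10
Reactants: 15 ethoxy acetal cycloadduct
Product: 16 cis-fused benzofuro-pyrano-flavan tetracycle (acetal carbon now bonded to the ortho carbon of the 3,5-bis(benzyloxy)phenoxy ring; H‑2, H‑3 and methine H all cis)
Conditions: TMSOTf (10 mol %), 4 Å MS, CH2Cl2, −78 °C; Et3N quench at −78 °C
Reagents that add atoms: none
Why: intramolecular Friedel–Crafts alkylation (5‑exo‑trig) of the cyclic oxocarbenium ion by the ortho carbon of the phloroglucinol‑type aryl ether (both ortho positions are equivalent); the tether forces the cis ring fusion, and the new stereocentre is removed again in step 11.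

Step 11
Reactants: 16 tetracycle
Product: 17 target (CNP0161875.1)
Conditions: H2 (1 atm), Pd(OH)2/C, NaHCO3, degassed THF–MeOH, rt; work‑up under Ar
Reagents that add atoms: none
Why: catalytic hydrogenolysis cleaves the eight O‑benzyl groups, the aryl bromide and the cyclic benzylic aryl ether C‑3–O‑7 of the temporary pyran (the bond type cleaved when pterocarpans are hydrogenolysed to isoflavans), while the non‑benzylic C‑2–O‑1 bond of the dihydrobenzofuran and the flavan ring should persist under these mild buffered conditions.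

**Compound list**

1 | (+)-epicatechin, (2S,3S) | Oc1cc2c(c(O)c1)C[C@H](O)[C@H](c1ccc(O)c(O)c1)O2 | starting material
2 | 5,7,3',4'-tetra-O-benzyl-(+)-epicatechin | C(c1ccccc1)Oc1cc2c(c(OCc3ccccc3)c1)C[C@H](O)[C@H](c1ccc(OCc3ccccc3)c(OCc3ccccc3)c1)O2 | intermediate
3 | 3,5,7,3',4'-penta-O-benzyl-(+)-epicatechin | C(c1ccccc1)Oc1cc2c(c(OCc3ccccc3)c1)C[C@H](OCc1ccccc1)[C@H](c1ccc(OCc3ccccc3)c(OCc3ccccc3)c1)O2 | intermediate
4 | 8-bromo-penta-O-benzyl-(+)-epicatechin | C(c1ccccc1)Oc1c(Br)c2c(c(OCc3ccccc3)c1)C[C@H](OCc1ccccc1)[C@H](c1ccc(OCc3ccccc3)c(OCc3ccccc3)c1)O2 | intermediate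
5 | C-6 N,N-dimethyliminium chloride of 4 | C(c1ccccc1)Oc1c(Br)c2c(c(OCc3ccccc3)c1C=[N+](C)C)C[C@H](OCc1ccccc1)[C@H](c1ccc(OCc3ccccc3)c(OCc3ccccc3)c1)O2.[Cl-] | intermediate (not isolated)
6 | 8-bromo-penta-O-benzyl-(+)-epicatechin-6-carbaldehyde | C(c1ccccc1)Oc1c(Br)c2c(c(OCc3ccccc3)c1C=O)C[C@H](OCc1ccccc1)[C@H](c1ccc(OCc3ccccc3)c(OCc3ccccc3)c1)O2 | intermediate
7 | 8-bromo-3,5,3',4'-tetra-O-benzyl-7-hydroxy-(+)-epicatechin-6-carbaldehyde | Oc1c(Br)c2c(c(OCc3ccccc3)c1C=O)C[C@H](OCc1ccccc1)[C@H](c1ccc(OCc3ccccc3)c(OCc3ccccc3)c1)O2 | intermediate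
8 | 4-bromo-1,2-bis(benzyloxy)benzene | Brc1ccc(OCc2ccccc2)c(OCc2ccccc2)c1 | starting material
9 | 6-{[3,4-bis(benzyloxy)phenyl](hydroxy)methyl}-8-bromo-3,5,3',4'-tetra-O-benzyl-(+)-epicatechin, 7-OH free, carbinol epimers | Oc1c(Br)c2c(c(OCc3ccccc3)c1C(O)c1ccc(OCc3ccccc3)c(OCc3ccccc3)c1)C[C@H](OCc1ccccc1)[C@H](c1ccc(OCc3ccccc3)c(OCc3ccccc3)c1)O2 | intermediate
10 | 3,5-bis(benzyloxy)phenol | Oc1cc(OCc2ccccc2)cc(OCc2ccccc2)c1 | starting material
11 | 2-bromo-1,1-diethoxyethane | CCOC(CBr)OCC | starting material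
12 | 1,3-bis(benzyloxy)-5-(2,2-diethoxyethoxy)benzene | CCOC(COc1cc(OCc2ccccc2)cc(OCc2ccccc2)c1)OCC | intermediate
13 | (Z)-1,3-bis(benzyloxy)-5-[(2-ethoxyethenyl)oxy]benzene | CCO/C=C\Oc1cc(OCc2ccccc2)cc(OCc2ccccc2)c1 | intermediate
14 | (E)-o-quinone methide: 6-[3,4-bis(benzyloxy)benzylidene]-7-oxo form of 9 (aryl anti to C-7=O) | O=C1C(Br)=C2O[C@@H](c3ccc(OCc4ccccc4)c(OCc4ccccc4)c3)[C@@H](OCc3ccccc3)CC2=C(OCc2ccccc2)/C1=C\c1ccc(OCc2ccccc2)c(OCc2ccccc2)c1 | intermediate (not isolated)
15 | cycloadduct: pyran ring O-7–CH(OEt)–CH[O-3,5-bis(benzyloxy)phenyl]–CH[3,4-bis(benzyloxy)phenyl]–C-6 fused to the protected 8-bromoflavan, the three ring substituents all cis | c1(OCc2ccccc2)cc(OCc2ccccc2)cc(c1)O[C@H]([C@H](c1ccc(OCc2ccccc2)c(OCc2ccccc2)c1)c1c(O5)c(Br)c3c(c1OCc1ccccc1)C[C@H](OCc1ccccc1)[C@H](c1ccc(OCc2ccccc2)c(OCc2ccccc2)c1)O3)[C@H]5OCC | intermediate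
16 | cis-fused tetracycle: 4,6-bis(benzyloxy)-2,3-dihydrobenzofuran whose C-3 is bonded to flavan O-7 and whose C-2 carries the methine bonded to flavan C-6 | C(c1ccccc1)Oc1cc(OCc2ccccc2)c2c(c1)O[C@H]([C@H](c1ccc(OCc3ccccc3)c(OCc3ccccc3)c1)c1c(O5)c(Br)c3c(c1OCc1ccccc1)C[C@H](OCc1ccccc1)[C@H](c1ccc(OCc4ccccc4)c(OCc4ccccc4)c1)O3)[C@@H]25 | intermediate
17 | target: (S)-2-{(R)-(3,4-dihydroxyphenyl)[(2S,3S)-epicatechin-6-yl]methyl}-2,3-dihydrobenzofuran-4,6-diol | Oc1cc(O)c2c(c1)O[C@H]([C@H](c1ccc(O)c(O)c1)c1c(O)cc3c(c1O)C[C@H](O)[C@H](c1ccc(O)c(O)c1)O3)C2 | target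

**Summary**

Total steps: 11. Longest linear sequence: 9 (steps 1–6, 9, 10, 11).

Steps most likely to fail:

1. Step 9. The o‑quinone methide is unusually cation‑stabilised, so facial discrimination by the catalyst may be poor, and acid‑promoted Friedel–Crafts alkylation of the electron‑rich aryl ether ring or hydrolysis of the enol ether may compete. The fallback sets out from 12 and 7 and returns at 16, using acid‑free o‑quinone methide generation and an auxiliary on the dienophile. Transacetalisation of 12 with (1R,2S)‑trans‑2‑phenylcyclohexanol (PPTS, toluene, removal of EtOH) would give the bis‑auxiliary acetal F1, and TMSOTf/iPr2NEt elimination the (Z)‑enol ether carrying the auxiliary F2. Aldehyde 7 would be converted with Boc2O/iPr2NEt/cat. DMAP into the aryl tert‑butyl carbonate F3. Addition of the Grignard reagent from 8 to F3 at −78 °C in the presence of F2, then warming, moves the Boc group to the benzylic alkoxide and expels tert‑butyl carbonate, generating 14 under magnesium templating. Its endo cycloaddition with F2 under auxiliary control (auxiliary enantiomer chosen to match) should give the auxiliary acetal F4. F4 treated as in step 10 loses the auxiliary and gives 16.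

2. Step 10. The new benzylic C‑3–O‑7 bond may ionise and the C‑3 cation may lose the C‑2 proton (aromatisation to a benzofuran, erasing C‑2). The fallback sets out from 15 and returns at 17 by making the aromatisation deliberate. TsOH (cat.), CH2Cl2, rt would convert 15 into the 2‑(diarylmethyl)benzofuran F5, in which the methine centre is retained and flavan O‑7 is free. Ru–NHC‑catalysed asymmetric hydrogenation of the 2‑substituted benzofuran (chiral NHC, KOtBu, H2) would then set C‑2 under catalyst control to give the protected dihydrobenzofuran F6. F6 under the conditions of step 11 gives 17.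

3. Step 8. The oxocarbenium ion may be captured by the neighbouring electron‑rich arene (cyclisation towards a benzofuran) before it is deprotonated, and Z/E control may be poor. The fallback sets out from 10 and returns at 13: copper‑catalysed, geometry‑retaining Ullmann‑type O‑vinylation of 10 with commercial (Z)‑1‑bromo‑2‑ethoxyethene (CuI, N,N‑dimethylglycine, Cs2CO3, dioxane, 90 °C) gives 13 directly without any oxocarbenium intermediate.

**Further compounds**

F1 | step 9 | 1,3-bis(benzyloxy)-5-{2,2-bis[(1R,2S)-2-phenylcyclohexyloxy]ethoxy}benzene | c1(OCc2ccccc2)cc(OCc2ccccc2)cc(c1)OCC(O[C@@H]1CCCC[C@H]1c1ccccc1)O[C@@H]1CCCC[C@H]1c1ccccc1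
F2 | step 9 | (Z)-1,3-bis(benzyloxy)-5-({2-[(1R,2S)-2-phenylcyclohexyloxy]ethenyl}oxy)benzene | c1(OCc2ccccc2)cc(OCc2ccccc2)cc(c1)O/C=C\O[C@@H]1CCCC[C@H]1c1ccccc1
F3 | step 9 | 7-O-tert-butoxycarbonyl derivative of aldehyde 7 | CC(C)(C)OC(=O)Oc1c(Br)c2c(c(OCc3ccccc3)c1C=O)C[C@H](OCc1ccccc1)[C@H](c1ccc(OCc3ccccc3)c(OCc3ccccc3)c1)O2
F4 | step 9 | analogue of 15 with (1R,2S)-2-phenylcyclohexyloxy in place of ethoxy at the acetal carbon | c1(OCc2ccccc2)cc(OCc2ccccc2)cc(c1)O[C@H]([C@H](c1ccc(OCc2ccccc2)c(OCc2ccccc2)c1)c1c(O5)c(Br)c3c(c1OCc1ccccc1)C[C@H](OCc1ccccc1)[C@H](c1ccc(OCc2ccccc2)c(OCc2ccccc2)c1)O3)[C@H]5O[C@@H]1CCCC[C@H]1c1ccccc1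
F5 | step 10 | 4,6-bis(benzyloxy)-2-{(R)-[3,4-bis(benzyloxy)phenyl](8-bromo-3,5,3',4'-tetra-O-benzyl-7-hydroxy-(+)-epicatechin-6-yl)methyl}benzofuran | C(c1ccccc1)Oc1cc(OCc2ccccc2)c2cc(oc2c1)[C@H](c1ccc(OCc3ccccc3)c(OCc3ccccc3)c1)c1c(O)c(Br)c3c(c1OCc1ccccc1)C[C@H](OCc1ccccc1)[C@H](c1ccc(OCc4ccccc4)c(OCc4ccccc4)c1)O3
F6 | step 10 | (S)-2,3-dihydro derivative of F5 (octa-O-benzyl 8-bromo form of the target, flavan 7-OH free) | C(c1ccccc1)Oc1cc(OCc2ccccc2)c2c(c1)O[C@H]([C@H](c1ccc(OCc3ccccc3)c(OCc3ccccc3)c1)c1c(O)c(Br)c3c(c1OCc1ccccc1)C[C@H](OCc1ccccc1)[C@H](c1ccc(OCc4ccccc4)c(OCc4ccccc4)c1)O3)C2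
F0 | step 8 | none | none
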